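## Retrosynthetic overview

1. Feature: ring A is a phloroglucinol ring frozen in a keto form. C8 lies between C7=O and the enol-ether carbon C8a–O1. It is quaternary and carries two identical prenyl groups, which leaves C4a=C8a and C5(OMe)=C6 as a cyclohexa-2,4-dienone.
2. Key disconnection: both C8–CH2(prenyl) bonds are cut in one operation. This re-aromatises ring A and leads back to unprotected (2S)-7-hydroxy-5-methoxyflavanone (alpinetin). In the forward direction it is a biomimetic one-pot double dearomative C8-prenylation under base-free Pd(0) catalysis.
3. C4–OH is traced back to C4=O. The ketone is kept through the key step because it blocks C4a, acidifies 7-OH and steers attack to C8. It is then reduced under 1,3-induction from C2 to give the 2,4-cis alcohol.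
4. Ring order: rings B and C and the C2 centre come with the chiral-pool flavanone. No ring is built; ring A is re-hybridised late. The classical sequence would instead use early C-prenylation, chalcone formation, cyclisation and resolution.
5. The prenyl donor is made in one step from prenol.

Key step: step 2

Assumption: commercial (−)-alpinetin is the (2S)-enantiomer drawn below. Its enantiomeric purity is checked by chiral HPLC before use.

## Route

Step 1
Reactants: 1 3-methylbut-2-en-1-ol (prenol); 2 di-tert-butyl dicarbonate
Product: 3 tert-butyl (3-methylbut-2-en-1-yl) carbonate
Conditions: Boc2O (1.1 equiv), Bu4NHSO4 (5 mol %), 30% aq NaOH, CH2Cl2, 0 °C to rt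
Reagents that add atoms: di-tert-butyl dicarbonate (2), CC(C)(C)OC(=O)OC(=O)OC(C)(C)C
Why: Phase-transfer O-acylation of a primary allylic alcohol with Boc2O is a routine mixed-carbonate formation that leaves the trisubstituted alkene untouched and creates no stereocentre.

Step 2
Reactants: 4 (2S)-7-hydroxy-5-methoxyflavanone, (−)-alpinetin; 3 tert-butyl (3-methylbut-2-en-1-yl) carbonate
Product: 6 (2S)-5-methoxy-8,8-bis(3-methylbut-2-enyl)-2-phenyl-2,3-dihydro-4H-chromene-4,7(8H)-dione, via (2S)-8-prenylalpinetin 5 (not isolated)
Conditions: 3 (2.05 equiv, slow addition), Pd(PPh3)4 (5 mol %), degassed THF, 0 °C to rt, Ar, no added base; neutral work-up, product kept at or below rt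
Reagents that add atoms: tert-butyl (3-methylbut-2-en-1-yl) carbonate (3), CC(C)=CCOC(=O)OC(C)(C)C
Why: Pd(0) ionises 3 to the π-(1,1-dimethylallyl)palladium cation, CO2 and tert-butoxide, the butoxide is consumed at once by the acidic 7-OH (a vinylogous acid through C4=O), and the ambident phenoxide attacks the unsubstituted allyl terminus, where O7-attack gives an aryl prenyl ether that Pd(0) re-ionises, so material should drain into irreversible C–C bond formation at C8, first to 5 after tautomerisation and then at the same carbon to the quaternary C8 of 6. The closest known reaction type is the Tsuji–Trost allylic dearomatisation of acylphloroglucinols and naphthols with allylic carbonates, and the step copies the presumed double action of an aromatic prenyltransferase. It closes no ring and creates no stereocentre (C8 carries two identical groups), but it forms both C8–C bonds and turns flat ring A into the dienone with C4a=C8a, C5(OMe)=C6 and C7=O in place. The step needs C8 over C6, C4a, O7 and C3: O1 is held coplanar by ring C and conjugated with C4=O, which fixes enol character in C7=C8, the 5-OMe can only turn its methyl group toward C6 because the peri C4=O closes the other side, C4a is blocked by the acyl carbon, and C3 is not enolised without base. It also needs C2 to survive, which the medium should secure because each alkoxide is quenched by phenol and almost no carbonate is left after the second allylation, so retro-oxa-Michael opening of 4, 5 or 6 should not start. After 6 no acidic O–H remains, so allylation should stop by itself.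

Step 3
Reactants: 6 (2S)-5-methoxy-8,8-bis(3-methylbut-2-enyl)-2-phenyl-2,3-dihydro-4H-chromene-4,7(8H)-dione
Product: 7 pongaflavanol, (2S,4S)-4-hydroxy-5-methoxy-8,8-bis(3-methylbut-2-enyl)-2-phenyl-3,4-dihydro-2H-chromen-7(8H)-one
Conditions: NaBH4 (1.0 equiv), CeCl3·7H2O (1.2 equiv), MeOH/THF 3:1, −78 °C; pH 7 phosphate buffer; chromatography on Et3N-deactivated silica
Reagents that add atoms: none
Why: The Luche 1,2-reduction should pick C4=O (a singly vinylogous ester next to CH2) over C7=O (donor-stabilised by both 5-OMe and O1 and neopentylic next to C8), and hydride should enter axially on the half-chair with 2-phenyl pseudo-equatorial, as in the reduction of flavanones and 2-substituted 2,3-dihydro-4H-pyran-4-ones, giving the pseudo-equatorial 4-OH cis to phenyl, i.e. (4S), while the low temperature keeps ring C closed and C2 untouched.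

## Compound list

1 | 3-methylbut-2-en-1-ol (prenol) | CC(C)=CCO | starting material
2 | di-tert-butyl dicarbonate | CC(C)(C)OC(=O)OC(=O)OC(C)(C)C | starting material
3 | tert-butyl (3-methylbut-2-en-1-yl) carbonate | CC(C)=CCOC(=O)OC(C)(C)C | intermediate
4 | (2S)-7-hydroxy-5-methoxyflavanone, (−)-alpinetin | COc1cc(O)cc2c1C(=O)C[C@@H](c1ccccc1)O2 | starting material
5 | (2S)-7-hydroxy-5-methoxy-8-(3-methylbut-2-enyl)flavanone, (2S)-8-prenylalpinetin | COc1cc(O)c(CC=C(C)C)c2c1C(=O)C[C@@H](c1ccccc1)O2 | intermediate
6 | (2S)-5-methoxy-8,8-bis(3-methylbut-2-enyl)-2-phenyl-2,3-dihydro-4H-chromene-4,7(8H)-dione | COC1=CC(=O)C(CC=C(C)C)(CC=C(C)C)C2=C1C(=O)C[C@@H](c1ccccc1)O2 | intermediate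
7 | pongaflavanol, (2S,4S)-4-hydroxy-5-methoxy-8,8-bis(3-methylbut-2-enyl)-2-phenyl-3,4-dihydro-2H-chromen-7(8H)-one | COC1=CC(=O)C(CC=C(C)C)(CC=C(C)C)C2=C1[C@@H](O)C[C@@H](c1ccccc1)O2 | target

## Step count and risks

Total step count: 3. Longest linear sequence: 3 (1 → 3 → 6 → 7), which is two steps from 4.

**Step 2 (key step).**
- What may go wrong: the π-prenyl complex may attack C6, or the reaction may stop at the O-prenyl ether or the mono-prenyl phenol. The electrophile may be lost as isoprene. Residual alkoxide may open ring C and erode C2.
- Fallback: the double alkylation is split into two mechanistically different C–C bond formations.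
  - It sets out from 4. Electrophilic iodination (NIS, DMF, 0 °C) should enter at the same bond-fixed C8 and give (2S)-7-hydroxy-8-iodo-5-methoxyflavanone F1.
  - A neutral Stille coupling of this iodide with tributyl(3-methylbut-2-enyl)stannane (Pd(PPh3)4, DMF, 80 °C) places the first prenyl group regiospecifically. It comes back to the route at 5, which is now isolated.
  - Only the dearomatising second allylation is then left. It uses one equivalent of 3 under the conditions of step 2 and leads to 6.

**Step 3.**
- What may go wrong: hydride may be delivered to C7 or to a conjugate position. Ring C may open by retro-oxa-Michael reaction in the basic borohydride medium. The peri 5-OMe may lower the facial selectivity.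
- Fallback: the control element is changed from substrate-controlled stoichiometric hydride to catalyst-controlled Noyori–Ikariya transfer hydrogenation in a near-neutral medium.
  - It sets out from 6 and comes back directly at 7, with RuCl[(S,S)-TsDPEN](p-cymene) (1 mol %), HCO2Na, H2O/CH2Cl2, rt.
  - The (S,S)-catalyst should deliver hydride to the face that gives (4S), which is matched with the (2S)-substrate.
  - The hindered C7=O should not fit the catalyst.
  - This fallback makes no compound outside the list (F0).

**Step 1.**
- What may go wrong: the symmetrical diprenyl carbonate may form, or Boc2O may hydrolyse before acyl transfer.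
- Fallback: pre-activation of the alcohol is dropped.
  - It sets out from 1 and 4 and comes back at 6.
  - It uses Pd(0)/Et3B-promoted Tsuji–Trost allylation with the free allylic alcohol (Pd(PPh3)4, Et3B, THF, rt to 50 °C). This variant is known to take naphthols and benzenepolyols through to gem-diallyl ketones.
  - This fallback makes no compound outside the list (F0).

## Further compounds

F1 | step 2 | (2S)-7-hydroxy-8-iodo-5-methoxyflavanone | COc1cc(O)c(I)c2c1C(=O)C[C@@H](c1ccccc1)O2
F0 | step 3 | none | none
F0 | step 1 | none | none
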